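(Readings and results were computed from invented constants, noise included.)

At 1.0 h the target in this flask was to be read, so I turned the question round and asked what the charges would need for target to go on forming up to that hour. A molecule of free catalyst stands at a fork at every moment: another turn, or capture by the stray impurity. If each stray impurity takes one free catalyst, what outlasts the capture can be reckoned from the charges. In the flask −23.0 µM is the catalyst surplus, the charged [free catalyst] less the charged [stray impurity].

the same everywhere: gas phase 0.84 mM (held); free catalyst 0.5 mol%

| charge | starting material | protic impurity | stray impurity | remark | time |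
|---|---|---|---|---|---|
| Monday's | 0.010 M | 0.20 mM | 49 µM | run made earlier |  |
| Tuesday's | 0.010 M | 0.20 mM | 110 µM | run made earlier |  |
| Wednesday's | 0.020 M | 0.20 mM | 73 µM | run made earlier |  |
| flask | 0.010 M | 0.200 mM | 73 µM |  | 1.0 h |

- Monday's (time / min: target / %): 8.00: 32.6; 15.0: 42.2; 25.0: 50.8; 30.0: 53.7; 40.0: 59.1; 50.0: 63.3
- Tuesday's (time / min: target / %): 8.00: 4.3; 15.0: 4.0; 25.0: 3.9; 30.0: 3.8; 40.0: 4.2; 50.0: 3.8
- Wednesday's (time / min: target / %): 10.0: 58.5; 20.0: 92.7; 30.0: 98.3; 40.0: 99.1; 50.0: 99.3

(scatter of a reading: 0.3 percentage points)

- at the start none of the gas is dissolved
- steps thought possible: gas phase <-> dissolved gas; starting material + dissolved gas + free catalyst -> free catalyst + target; 2 dissolved gas -> self-condensation product; starting material + protic impurity -> quenched substrate; free catalyst + stray impurity -> spent catalyst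

- how much target there is at 1.0 h, in percent of the starting material charged
- the change that raises the amount of target at 1.0 h, in percent of the starting material charged most ("none" if none brings more than 2 percentage points) (noon / spring / winter / none)
- amount of target at 1.0 h, in percent of the starting material charged, after noon

- noon: doubling the saturation concentration of gas phase, all else as stated
- spring: doubling the transfer coefficient of the gas phase, all else as stated
- winter: doubling the amount of free catalyst, all else as stated

The runs read well against it. Monday's run, with a surplus of 1.00 µM, was still climbing at 63.3%, Wednesday's, with 27.0 µM, reached 99.3%, and Tuesday's, with −60.0 µM, stood flat near 3.8%. In these runs a rising target went with a positive surplus, and this flask stood 23.0 µM short of zero, with free catalyst as the limiting reagent of the capture step. Its surplus lay above Tuesday's, so I expected a flat plateau higher than Tuesday's. Winter lifted the surplus to 27.0 µM, whereas noon and spring left it where it was, so I chose winter.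

The forecast, holding that “all catalyst dies within a few minutes”, gave 10.5%, chose winter, and gave 19.5% after noon.

The flask gave 9.95%, winter gained 88 percentage points, and noon gave 17.4%.

    gas phase ⇌ dissolved gas, rate k1*(csat - [dissolved gas]) (kL = 0.0300 s⁻¹)
    starting material + dissolved gas + free catalyst → free catalyst + target (k = 3.60 × 10⁵ M⁻² s⁻¹)
    2 dissolved gas → self-condensation product (k = 20.0 M⁻¹ s⁻¹)
    starting material + protic impurity → quenched substrate (k = 14.0 M⁻¹ s⁻¹)
    free catalyst + stray impurity → spent catalyst (k = 860 M⁻¹ s⁻¹)

The target at 1.0 h had moved by 5 points already at 62.8 µM of stray impurity, where the surplus was still −12.8 µM, so a change that left the surplus negative was enough to move the answer; a surplus above zero is what the neighbouring flask shows. With 0.040 M of starting material at the same loading, the charged [stray impurity] remained 73 µM while the charged [free catalyst] rose to 200 µM, a surplus of 127 µM, or 63.5% of its charge. That neighbouring flask held 63.5% of its catalyst free at 1.00 h, and its target stood at 99.5%.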